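**Plan**

1. Retrosynthesis: after removal of the C8 acetate and the C5 O-methyl group, the C4–C5 bond is cut; this opens the six-membered ring C1–C2–C3–C4–C5–C8 and leaves a cyclopentanone (ring C1–C7–C6–C5–C8) with a 2-methoxy-3-oxopropyl arm (C2–C3–C4) on C1.
2. Enabling feature: the C4 ketone is bonded directly to the fully substituted, oxygen-bearing bridgehead C5 inside that six-membered ring. This tertiary α-ketol is the retron of an aldehyde (C4) plus ketone (C5) benzoin reaction.
3. Further cuts: C6–aryl (conjugate addition), C1–C2 and C1–allyl (two enolate alkylations), C7–methyl (cuprate addition to a 4-silyloxycyclopentenone). The C5 ketone and C8 oxygen come from a 1,2-carbonyl transposition of the C8 ketone that served the alkylations.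
4. Forward: the five-membered ring is present from the start; methyl, allyl and a four-carbon arm are attached, the arm is oxidised to a methoxy diol acetonide, aryl and the two ring oxygens follow, the aldehyde is unmasked, and the six-membered ring is closed last.
5. Stereochemistry: the silyloxy centre of the starting enone sets C7; C7 relays to C1 (second alkylation anti to methyl) and to C6 (aryl anti to methyl); C6 places the C5 hydroxyl, which directs hydride to C8; C3 comes from a reagent-controlled asymmetric epoxidation opened by methanol with inversion; C5 is fixed by the tether in the ring closure.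

Key step: step 13

Convention: locants C1–C8 are those of the target bicycle in every compound (C1 quaternary allyl carbon, C2 CH2, C3 CH–OMe, C4 C=O, C5, C6 CH–aryl, C7 CH–Me, C8 oxygenated bridge carbon). β is the face of the five-membered ring that carries the C7 methyl, α the other face.

Assumption: the (S)-enantiomer of the silyloxy enone 1 and the aryl Grignard solution 14 are taken to be purchasable.

**Route**

Step 1
Reactants: 1 (S)-4-(tert-butyldimethylsilyloxy)cyclopent-2-en-1-one; 2 allyl bromide
Product: 5 (4R,5S)-5-allyl-4-methylcyclopent-2-en-1-one, via lithium enolate 3 (not isolated), via silyloxy ketone 4 (not isolated)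
Conditions: Me2CuLi (from MeLi, CuI), Et2O, −78 °C; then 2, HMPA, −78 → −20 °C; then DBU, 0 °C, short reaction time
Reagents that add atoms: lithium dimethylcuprate, [Li+].C[Cu-]C
Why: Gilman cuprate conjugate addition places methyl anti to the silyloxy group (this sets C7), the regiodefined enolate is C-allylated as in a three-component enone coupling, and DBU then removes silanol by E1cB elimination, which moves the enone so that the carbonyl (later C8) is flanked by the allylated carbon (later C1), whose configuration is of no consequence because it is enolised next.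

Step 2
Reactants: 5 (4R,5S)-5-allyl-4-methylcyclopent-2-en-1-one; 6 (E)-1,4-dibromobut-2-ene
Product: 8 (4R,5S)-5-allyl-5-[(E)-4-bromobut-2-en-1-yl]-4-methylcyclopent-2-en-1-one, via lithium enolate 7 (not isolated)
Conditions: LiN(iPr)2, THF, −78 °C; enolate added to 6 (4 equiv), DMPU, −78 → −30 °C
Reagents that add atoms: none
Why: Kinetic α′-deprotonation of the cyclopentenone and SN2 alkylation of the cross-conjugated enolate with the allylic dibromide, kept in excess to prevent double alkylation, should take place anti to the adjacent C7 methyl group, which builds the C1 quaternary centre with the four-carbon arm on the α face and allyl cis to methyl.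

Step 3
Reactants: 8 (4R,5S)-5-allyl-5-[(E)-4-bromobut-2-en-1-yl]-4-methylcyclopent-2-en-1-one
Product: 10 (4R,5S)-5-allyl-5-[(E)-4-hydroxybut-2-en-1-yl]-4-methylcyclopent-2-en-1-one, via formate ester 9 (not isolated)
Conditions: HCO2Na, DMF, 40 °C; then MeOH, K2CO3 (5 mol %), 0 °C
Reagents that add atoms: sodium formate, [Na+].[O-]C=O
Why: SN2 displacement of the primary allylic bromide by formate with retention of the E geometry, followed by base-catalysed transesterification of the formate with methanol, should unveil the allylic alcohol under conditions too mild to affect the enone.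

Step 4
Reactants: 10 (4R,5S)-5-allyl-5-[(E)-4-hydroxybut-2-en-1-yl]-4-methylcyclopent-2-en-1-one
Product: 11 epoxy alcohol, arm = [(2R,3R)-3-(hydroxymethyl)oxiran-2-yl]methyl
Conditions: Ti(OiPr)4 (10 mol %), D-(−)-diethyl tartrate (12 mol %), t-BuOOH, 4 Å MS, CH2Cl2, −20 °C
Reagents that add atoms: tert-butyl hydroperoxide, CC(C)(C)OO
Why: Sharpless asymmetric epoxidation is reagent-controlled and confined to the allylic alcohol, so with D-(−)-tartrate the E olefin should give the (2R,3R)-epoxy alcohol whatever the ring stereocentres, while the enone and the allyl group stay untouched.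

Step 5
Reactants: 11 epoxy alcohol
Product: 12 methoxy diol, arm = (2S,3R)-3,4-dihydroxy-2-methoxybutyl
Conditions: Eu(OTf)3 (10 mol %), 2,6-di-tert-butyl-4-methylpyridine (10 mol %), MeOH, rt
Reagents that add atoms: methanol, CO
Why: Lewis-acid-catalysed, hydroxyl-chelated alcoholysis of a 2,3-epoxy alcohol occurs at the distal carbon (C-3 of the epoxy alcohol, C3 here) with inversion, which sets the C3 methoxy stereocentre as S and leaves a terminal 1,2-diol for later glycol cleavage.

Step 6
Reactants: 12 methoxy diol
Product: 13 acetonide enone, arm = (2S)-2-[(4R)-2,2-dimethyl-1,3-dioxolan-4-yl]-2-methoxyethyl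
Conditions: Me2C(OMe)2, PPTS (cat.), CH2Cl2, rt
Reagents that add atoms: 2,2-dimethoxypropane, COC(C)(C)OC
Why: Acid-catalysed acetal exchange protects the terminal 1,2-diol as its acetonide, which masks the future aldehyde through the organometallic, oxidation and hydride steps.

Step 7
Reactants: 13 acetonide enone; 14 3,4-dimethoxyphenylmagnesium bromide
Product: 15 trimethylsilyl enol ether (C8–OSiMe3, C5=C8, 6α-aryl)
Conditions: 3,4-(MeO)2C6H3MgBr, CuBr·SMe2 (10 mol %), Me3SiCl, HMPA, THF, −78 °C; Et3N, pentane work-up
Reagents that add atoms: chlorotrimethylsilane, C[Si](C)(C)Cl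
Why: Copper-catalysed, silyl-chloride-accelerated conjugate addition of the aryl Grignard reagent should occur anti to the neighbouring C7 methyl group (the two CH2 substituents on C1 shield both faces alike), which sets C6 with aryl on the α face, and the C8 enolate is trapped regiospecifically as the silyl enol ether.

Step 8
Reactants: 15 trimethylsilyl enol ether
Product: 17 5β-hydroxy C8 ketone, via silyloxy epoxide 16 (not isolated)
Conditions: DMDO, acetone/CH2Cl2, −78 → −30 °C; then MeOH, citric acid (cat.), 0 °C
Reagents that add atoms: dimethyldioxirane, CC1(C)OO1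
Why: Rubottom-type oxidation: the dioxirane epoxidises the electron-rich silyl enol ether much faster than the allyl double bond and from the β face opposite the C6 aryl group, and acidic methanolysis of the silyloxy epoxide gives the C5 β-hydroxy ketone.

Step 9
Reactants: 17 5β-hydroxy C8 ketone
Product: 18 5β,8α-diol
Conditions: Me4NBH(OAc)3, MeCN/AcOH (1:1), −30 → −20 °C
Reagents that add atoms: none
Why: Hydroxyl-directed reduction with triacetoxyborohydride (Evans–Saksena type) delivers hydride intramolecularly from the C5 alkoxyborohydride to the β face of the hindered C8 ketone, so the new C8 hydroxyl should lie on the α face, trans to the C5 hydroxyl and cis to the arm.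

Step 10
Reactants: 18 5β,8α-diol
Product: 19 8α-hydroxy C5 ketone
Conditions: TEMPO (10 mol %), PhI(OAc)2 (1.1 equiv), CH2Cl2, rt
Reagents that add atoms: none
Why: Oxoammonium (nitroxyl-catalysed) oxidation responds strongly to steric hindrance, so the C5 hydroxyl between two CH carbons should be oxidised in preference to the neopentyl-type C8 hydroxyl next to quaternary C1, which completes the 1,2-carbonyl transposition.

Step 11
Reactants: 19 8α-hydroxy C5 ketone
Product: 20 8α-(tert-butyldimethylsilyloxy) C5 ketone with acetonide arm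
Conditions: tBuMe2SiOTf, 2,6-lutidine, CH2Cl2, −78 → 0 °C
Reagents that add atoms: tert-butyldimethylsilyl triflate, CC(C)(C)[Si](C)(C)OS(=O)(=O)C(F)(F)F
Why: Silylation with the silyl triflate and a hindered pyridine base protects the hindered secondary C8 alcohol at low temperature without enolising the adjacent ketone.

Step 12
Reactants: 20 8α-silyloxy C5 ketone with acetonide arm
Product: 22 keto aldehyde (arm = (S)-2-methoxy-3-oxopropyl), via free diol 21 (not isolated)
Conditions: H5IO6, EtOAc, rt
Reagents that add atoms: none
Why: Periodic acid hydrolyses the terminal acetonide and cleaves the resulting 1,2-diol in the same flask (glycol cleavage), which releases the α-methoxy aldehyde under non-basic conditions that should leave C3, C6 and C8 unchanged.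

Step 13
Reactants: 22 keto aldehyde
Product: 23 bicyclo[3.2.1]octane acyloin (C4 ketone, C5 β-hydroxyl, C8 silyl ether)
Conditions: 2-(pentafluorophenyl)-6,7-dihydro-5H-pyrrolo[2,1-c][1,2,4]triazol-2-ium tetrafluoroborate (20 mol %), Et3N (20 mol %), toluene (0.02 M), rt → 40 °C
Reagents that add atoms: none
Why: The triazolylidene adds to the unhindered C4 aldehyde and proton transfer gives the enaminol (acyl-anion equivalent), which adds to the C5 ketone; proton transfer and loss of the carbene then leave the tertiary α-ketol. The closest known reaction type is the carbene-catalysed intramolecular crossed benzoin of keto aldehydes that delivers five- and six-membered cyclic tertiary acyloins. The six-membered ring C1–C2–C3–C4–C5–C8 closes in a 6-exo-trig mode onto the ring carbonyl and thereby creates the bicyclo[3.2.1]octane. C5 is the only new stereocentre and is set by the tether: the arm sits on the α face of C1 and can reach C5 only from that face, so the hydroxyl is forced to the β face. The step needs chemoselectivity (aldehyde as donor, ketone as acceptor), which is inherent because a ketone cannot form the acyl-anion equivalent and high dilution disfavours aldehyde homo-coupling. It also needs the C3, C6 and C8 centres to survive, which the acidic N-pentafluorophenyl triazolium salt secures by working with a catalytic amount of a weak amine base.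

Step 14
Reactants: 23 bicyclic acyloin
Product: 24 C5 methyl ether
Conditions: MeOTf, 2,6-di-tert-butyl-4-methylpyridine, CH2Cl2, 40 °C
Reagents that add atoms: methyl triflate, COS(=O)(=O)C(F)(F)F
Why: O-Methylation of the tertiary alcohol with methyl triflate and a non-nucleophilic pyridine base is an SN2 reaction on the methylating agent that needs no alkoxide, which should avoid α-ketol rearrangement and retro-benzoin cleavage.

Step 15
Reactants: 24 C5 methyl ether
Product: 25 C8 alcohol
Conditions: HF·pyridine, pyridine, THF, 0 °C → rt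
Reagents that add atoms: none
Why: Fluoride-induced cleavage of the silyl ether with buffered HF·pyridine is weakly acidic, so the C3 centre next to the ketone should not epimerise.

Step 16
Reactants: 25 C8 alcohol
Product: 26 target acetate
Conditions: Ac2O, DMAP (cat.), pyridine, CH2Cl2, rt
Reagents that add atoms: acetic anhydride, CC(=O)OC(C)=O
Why: Nucleophile-catalysed (DMAP) acylation of the secondary C8 alcohol with acetic anhydride gives the acetate and thus the target.

**Compound list**

1 | (S)-4-(tert-butyldimethylsilyloxy)cyclopent-2-en-1-one | O=C1C=C[C@@H](O[Si](C)(C)C(C)(C)C)C1 | starting material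
2 | allyl bromide | C=CCBr | starting material
3 | lithium enolate of the 3-methyl-4-silyloxycyclopentanone (methyl trans to silyloxy) | [Li]OC1=C[C@H](C)[C@@H](O[Si](C)(C)C(C)(C)C)C1 | intermediate
4 | (2S,3S,4S)-2-allyl-3-methyl-4-(tert-butyldimethylsilyloxy)cyclopentan-1-one | C=CC[C@H]1[C@H](C)[C@@H](O[Si](C)(C)C(C)(C)C)CC1=O | intermediate
5 | (4R,5S)-5-allyl-4-methylcyclopent-2-en-1-one | C=CC[C@H]1[C@H](C)C=CC1=O | intermediate
6 | (E)-1,4-dibromobut-2-ene | BrC/C=C/CBr | starting material
7 | lithium cross-conjugated enolate of 5 | C=CCC1=C(O[Li])C=C[C@H]1C | intermediate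
8 | (4R,5S)-5-allyl-5-[(E)-4-bromobut-2-en-1-yl]-4-methylcyclopent-2-en-1-one (allyl cis to methyl) | C=CC[C@]1(C/C=C/CBr)[C@H](C)C=CC1=O | intermediate
9 | formate ester of allylic alcohol 10 | C=CC[C@]1(C/C=C/COC=O)[C@H](C)C=CC1=O | intermediate
10 | (4R,5S)-5-allyl-5-[(E)-4-hydroxybut-2-en-1-yl]-4-methylcyclopent-2-en-1-one | C=CC[C@]1(C/C=C/CO)[C@H](C)C=CC1=O | intermediate
11 | (4R,5S)-5-allyl-5-{[(2R,3R)-3-(hydroxymethyl)oxiran-2-yl]methyl}-4-methylcyclopent-2-en-1-one | C=CC[C@]1(C[C@H]2O[C@@H]2CO)[C@H](C)C=CC1=O | intermediate
12 | (4R,5S)-5-allyl-5-[(2S,3R)-3,4-dihydroxy-2-methoxybutyl]-4-methylcyclopent-2-en-1-one | C=CC[C@]1(C[C@H](OC)[C@H](O)CO)[C@H](C)C=CC1=O | intermediate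
13 | (4R,5S)-5-allyl-5-{(2S)-2-[(4R)-2,2-dimethyl-1,3-dioxolan-4-yl]-2-methoxyethyl}-4-methylcyclopent-2-en-1-one | C=CC[C@]1(C[C@H](OC)[C@H]2COC(C)(C)O2)[C@H](C)C=CC1=O | intermediate
14 | 3,4-dimethoxyphenylmagnesium bromide | COc1ccc([Mg]Br)cc1OC | starting material
15 | C8 trimethylsilyl enol ether (C5=C8) with 6α-(3,4-dimethoxyphenyl), 7β-methyl, 1β-allyl and the 1α acetonide arm | C=CC[C@]1(C[C@H](OC)[C@H]2COC(C)(C)O2)[C@H](C)[C@@H](c3ccc(OC)c(OC)c3)C=C1O[Si](C)(C)C | intermediate
16 | 5β,8β-epoxide of 15 (silyloxy epoxide) | C=CC[C@]1(C[C@H](OC)[C@H]3COC(C)(C)O3)[C@H](C)[C@@H](c4ccc(OC)c(OC)c4)[C@@H]2O[C@]12O[Si](C)(C)C | intermediate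
17 | 5β-hydroxy C8 ketone (6α-aryl, 7β-methyl, 1β-allyl, 1α acetonide arm) | C=CC[C@]1(C[C@H](OC)[C@H]2COC(C)(C)O2)[C@H](C)[C@@H](c3ccc(OC)c(OC)c3)[C@H](O)C1=O | intermediate
18 | 5β,8α-diol (trans) | C=CC[C@]1(C[C@H](OC)[C@H]2COC(C)(C)O2)[C@H](C)[C@@H](c3ccc(OC)c(OC)c3)[C@H](O)[C@H]1O | intermediate
19 | 8α-hydroxy C5 ketone | C=CC[C@]1(C[C@H](OC)[C@H]2COC(C)(C)O2)[C@H](C)[C@@H](c3ccc(OC)c(OC)c3)C(=O)[C@H]1O | intermediate
20 | 8α-(tert-butyldimethylsilyloxy) C5 ketone with acetonide arm | C=CC[C@]1(C[C@H](OC)[C@H]2COC(C)(C)O2)[C@H](C)[C@@H](c3ccc(OC)c(OC)c3)C(=O)[C@H]1O[Si](C)(C)C(C)(C)C | intermediate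
21 | free diol from acetonide hydrolysis of 20 | C=CC[C@]1(C[C@H](OC)[C@H](O)CO)[C@H](C)[C@@H](c2ccc(OC)c(OC)c2)C(=O)[C@H]1O[Si](C)(C)C(C)(C)C | intermediate
22 | keto aldehyde: 4β-allyl-2α-(3,4-dimethoxyphenyl)-3β-methyl-5α-silyloxycyclopentanone with a 4α-[(S)-2-methoxy-3-oxopropyl] arm (cyclopentanone locants) | C=CC[C@]1(C[C@H](OC)C=O)[C@H](C)[C@@H](c2ccc(OC)c(OC)c2)C(=O)[C@H]1O[Si](C)(C)C(C)(C)C | intermediate
23 | bicyclo[3.2.1]octane acyloin: C4 ketone, C5 tertiary hydroxyl, C8 silyl ether | C=CC[C@]12C[C@H](OC)C(=O)[C@](O)([C@H](c3ccc(OC)c(OC)c3)[C@H]1C)[C@H]2O[Si](C)(C)C(C)(C)C | intermediate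
24 | C5 methyl ether of 23 | C=CC[C@]12C[C@H](OC)C(=O)[C@](OC)([C@H](c3ccc(OC)c(OC)c3)[C@H]1C)[C@H]2O[Si](C)(C)C(C)(C)C | intermediate
25 | C8 alcohol | C=CC[C@]12C[C@H](OC)C(=O)[C@](OC)([C@H](c3ccc(OC)c(OC)c3)[C@H]1C)[C@H]2O | intermediate
26 | 1-allyl-6-(3,4-dimethoxyphenyl)-3,5-dimethoxy-7-methyl-4-oxobicyclo[3.2.1]octan-8-yl acetate, (1S,3S,5S,6S,7R,8S) with the locants used here | C=CC[C@]12C[C@H](OC)C(=O)[C@](OC)([C@H](c3ccc(OC)c(OC)c3)[C@H]1C)[C@H]2OC(C)=O | target

**Step count**

Total steps: 16. Longest linear sequence: 16 (the route is fully linear from 1).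

**Steps most likely to fail, with fallbacks**

1. Step 13 (ring closure). Addition of the acyl-anion equivalent to the hindered C5 ketone may be slower than base-induced side processes: aldol closure from the C6 enolate onto the aldehyde, or epimerisation at C3 or C8. The closure may also stall at an unfavourable equilibrium. The fallback replaces umpolung by reductive coupling. Starting from keto aldehyde 22, an intramolecular pinacol coupling with low-valent titanium (TiCl3, Zn–Cu couple, DME, 0 °C) should form the same C4–C5 bond and ring and give the bicyclic 4,5-diol F1, whose C4 configuration does not matter. Oxidation of its secondary C4 hydroxyl with Dess–Martin periodinane, which cannot touch the tertiary C5 hydroxyl, rejoins the route at acyloin 23.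

2. Step 10 (selective oxidation). Site selectivity between the two secondary hydroxyls may be poor, or oxidation may run on to the 1,2-dione. The fallback differentiates the hydroxyls by protection. From diol 18, the more accessible C5 hydroxyl is silylated with Et3SiCl and imidazole at −40 °C to give the 5-O-triethylsilyl ether F2. tBuMe2SiOTf and 2,6-lutidine then cap the C8 hydroxyl to give the bis-silyl ether F3. Buffered HF·pyridine at 0 °C removes only the triethylsilyl group to give the 5-alcohol F4. Dess–Martin oxidation of F4 gives ketone 20, where the route continues.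

3. Step 14 (methylation of the tertiary alcohol). Conversion of the shielded tertiary hydroxyl may be incomplete, or α-ketol rearrangement may set in if forcing conditions are needed. The fallback changes the order so that the bulky silyl ether is gone before methylation. From acyloin 23, HF·pyridine frees the C8 hydroxyl to give the diol F5. Ac2O in pyridine without DMAP at 0 °C acetylates only the secondary C8 hydroxyl to give the hydroxy acetate F6. Methylation of the now less shielded tertiary hydroxyl with Me3OBF4 and 1,8-bis(dimethylamino)naphthalene gives the target 26 directly.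

**Further compounds**

F1 | step 13 | bicyclic 4,5-diol from pinacol coupling of 22 (C4 carbinol of either configuration) | C=CC[C@]12C[C@H](OC)C(O)[C@](O)([C@H](c3ccc(OC)c(OC)c3)[C@H]1C)[C@H]2O[Si](C)(C)C(C)(C)C
F2 | step 10 | 5-O-triethylsilyl ether of diol 18 | C=CC[C@]1(C[C@H](OC)[C@H]2COC(C)(C)O2)[C@H](C)[C@@H](c3ccc(OC)c(OC)c3)[C@H](O[Si](CC)(CC)CC)[C@H]1O
F3 | step 10 | 5-O-triethylsilyl 8-O-tert-butyldimethylsilyl bis-ether | C=CC[C@]1(C[C@H](OC)[C@H]2COC(C)(C)O2)[C@H](C)[C@@H](c3ccc(OC)c(OC)c3)[C@H](O[Si](CC)(CC)CC)[C@H]1O[Si](C)(C)C(C)(C)C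
F4 | step 10 | 5β-alcohol with 8α-tert-butyldimethylsilyl ether | C=CC[C@]1(C[C@H](OC)[C@H]2COC(C)(C)O2)[C@H](C)[C@@H](c3ccc(OC)c(OC)c3)[C@H](O)[C@H]1O[Si](C)(C)C(C)(C)C
F5 | step 14 | bicyclic 5,8-diol (desilylated acyloin) | C=CC[C@]12C[C@H](OC)C(=O)[C@](O)([C@H](c3ccc(OC)c(OC)c3)[C@H]1C)[C@H]2O
F6 | step 14 | 8-acetate with free tertiary C5 hydroxyl | C=CC[C@]12C[C@H](OC)C(=O)[C@](O)([C@H](c3ccc(OC)c(OC)c3)[C@H]1C)[C@H]2OC(C)=O
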